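**Retrosynthetic overview**
- The six-membered carbocycle is closed last, by a base-induced intramolecular Claisen acyl transfer in a β-diketo γ-lactone (ring bond C2–C3); the lactone oxygen becomes the C6 hydroxyl.
- The β-diketone comes from conjugate hydration of a 4-acyloxy ynone.
- Key disconnection is ring bond C1–C6, between the future ring ketone carbon and the carbinol carbon, both natively electrophilic. The zinc acetylide of a terminal ynone acts as a β-ketoacyl anion equivalent and adds enantioselectively to methyl 4-oxobutanoate, setting C6 as R.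
- The ynone comes from a Weinreb amide and ethynyl Grignard; the (7E,9E)-diene from hydroboration/Suzuki coupling of an oct-7-ynamide with (E)-1-iododecene (from dec-1-yne).
- Ring order: temporary γ-lactone directly after the key step, then the carbocycle.

Assumption: with this new donor, Me2Zn/(S,S)-ProPhenol (ligand: 2,6-bis{[(S)-2-(hydroxydiphenylmethyl)pyrrolidin-1-yl]methyl}-4-methylphenol) is taken to deliver the alkynyl group to the Si face of the aldehyde; if the sense proves to be the reverse, the (R,R)-ligand is used with nothing else changed.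

**Step 1**
Reactants: 1 dec-1-yne
Product: 3 (E)-1-iododec-1-ene, via alkenylzirconocene chloride 2 (not isolated)
Conditions: Cp2Zr(H)Cl (1.2 equiv), THF, rt, 1 h; then I2 (1.2 equiv), 0 °C
Reagents that add atoms: iodine, II; Cp2Zr(H)Cl, [H][Zr](Cl)(C1C=CC=C1)C1C=CC=C1 (its atoms stay only in intermediate 2)
Why: Schwartz hydrozirconation adds Zr–H syn and anti-Markovnikov across the terminal alkyne and iodinolysis of the C–Zr bond goes with retention, so only the (E)-vinyl iodide forms.

**Step 2**
Reactants: 4 oct-7-ynoic acid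
Product: 5 N-methoxy-N-methyloct-7-ynamide
Conditions: MeNHOMe·HCl (1.2 equiv), EDC·HCl (1.3 equiv), DMAP (10 mol%), Et3N (2.5 equiv), CH2Cl2, 0 °C → rt
Reagents that add atoms: N,O-dimethylhydroxylamine hydrochloride, CNOC.Cl
Why: Carbodiimide amide coupling (Weinreb amide formation) is routine and leaves the terminal alkyne untouched.

**Step 3**
Reactants: 5 N-methoxy-N-methyloct-7-ynamide; 3 (E)-1-iododec-1-ene
Product: 7 (7E,9E)-N-methoxy-N-methyloctadeca-7,9-dienamide, via alkenylboronate 6 (not isolated)
Conditions: HBpin (1.3 equiv), Cy2BH (5 mol%), neat, rt; then 3, Pd(PPh3)4 (5 mol%), 3 M aq K3PO4, THF, 60 °C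
Reagents that add atoms: pinacolborane, B1OC(C)(C)C(C)(C)O1 (its atoms stay only in intermediate 6)
Why: Cy2BH-catalysed syn hydroboration gives the (E)-alkenylboronate and Suzuki–Miyaura coupling with zerovalent palladium retains the geometry of both alkenyl partners, so the (7E,9E)-diene is set stereospecifically while the Weinreb amide is inert to both stages.

**Step 4**
Reactants: 7 (7E,9E)-N-methoxy-N-methyloctadeca-7,9-dienamide
Product: 8 (9E,11E)-icosa-9,11-dien-1-yn-3-one
Conditions: HC≡CMgBr (0.5 M in THF, 3 equiv), THF, 0 °C → rt; inverse quench into cold 1 M HCl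
Reagents that add atoms: ethynylmagnesium bromide, C#C[Mg]Br
Why: Weinreb ketone synthesis, in which the chelated tetrahedral magnesium intermediate stops at single addition and the cold acidic inverse quench removes MeNHOMe before it can add to the terminal ynone.

**Step 5 (key step)**
Reactants: 8 (9E,11E)-icosa-9,11-dien-1-yn-3-one; 9 methyl 4-oxobutanoate
Product: 11 (5R)-5-[(9E,11E)-3-oxoicosa-9,11-dien-1-yn-1-yl]dihydrofuran-2(3H)-one, via hydroxy ynone ester 10 (not isolated)
Conditions: (S,S)-ProPhenol (20 mol%), Me2Zn (2.5 equiv), Ph3P=O (40 mol%), toluene, 0 °C, slow addition of 9 (2 equiv); 1 M HCl work-up; then TsOH·H2O (5 mol%), CH2Cl2, rt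
Reagents that add atoms: none
Why: Proposed new method: Me2Zn with the amino-alkoxide ligand zincates the acidic sp C–H of ynone 8 to give an alkynylzinc that behaves as a β-ketoacyl anion equivalent (its metalated carbon becomes ring ketone C1 after hydration), and the dinuclear zinc pocket, holding the aldehyde on one zinc and the alkynyl on the other, transfers it to the Si face of 9 to set C6 as R, after which the γ-hydroxy ester closes 5-exo to the lactone under acid; the closest known reaction is the Me2Zn/ProPhenol-catalysed asymmetric alkynylation of aldehydes with methyl propiolate and other electron-poor alkynes, the ynone ketone being far less electrophilic than the aldehyde.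

**Step 6**
Reactants: 11 (5R)-5-[(9E,11E)-3-oxoicosa-9,11-dien-1-yn-1-yl]dihydrofuran-2(3H)-one
Product: 13 (5R)-5-[(9E,11E)-3-oxoicosa-9,11-dienoyl]dihydrofuran-2(3H)-one, via diethylamino enone 12 (not isolated)
Conditions: Et2NH (1.1 equiv), THF, 0 °C, 30 min; then 1 M aq HCl, THF, rt
Reagents that add atoms: water, O; diethylamine, CCNCC (its atoms stay only in intermediate 12)
Why: Aza-Michael addition puts nitrogen on the β-carbon of the ynone (the former acetylide carbon) and mild acid hydrolysis of the vinylogous amide unveils the latent ketone (net conjugate hydration), while the carbinol oxygen is tied up in the lactone so no 3(2H)-furanone can form and the C–H at the stereocentre is not touched.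

**Step 7**
Reactants: 13 (5R)-5-[(9E,11E)-3-oxoicosa-9,11-dienoyl]dihydrofuran-2(3H)-one
Product: 14 (6R)-3,6-dihydroxy-2-[(7E,9E)-octadeca-7,9-dienoyl]cyclohex-2-en-1-one
Conditions: t-BuOK (1.1 equiv), THF, 0 °C → rt; 1 M HCl quench
Reagents that add atoms: none
Why: Intramolecular Claisen (Dieckmann-type) acyl transfer in which the central carbon of the diketonate attacks the lactone carbonyl through a six-membered transition state, the C6 alkoxide is the leaving group, and formation of the strongly acidic triketone enolate drives the equilibrium, while a single equivalent of base leaves the C6–H alone so the R centre is kept.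

**Compound list**
1 | dec-1-yne | C#CCCCCCCCC | starting material
2 | chlorobis(cyclopentadienyl)[(E)-dec-1-en-1-yl]zirconium | CCCCCCCC/C=C/[Zr](Cl)(C1C=CC=C1)C1C=CC=C1 | intermediate (not isolated)
3 | (E)-1-iododec-1-ene | CCCCCCCC/C=C/I | intermediate
4 | oct-7-ynoic acid | C#CCCCCCC(=O)O | starting material
5 | N-methoxy-N-methyloct-7-ynamide | C#CCCCCCC(=O)N(C)OC | intermediate
6 | (E)-N-methoxy-N-methyl-8-(4,4,5,5-tetramethyl-1,3,2-dioxaborolan-2-yl)oct-7-enamide | CON(C)C(=O)CCCCC/C=C/B1OC(C)(C)C(C)(C)O1 | intermediate (not isolated)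
7 | (7E,9E)-N-methoxy-N-methyloctadeca-7,9-dienamide | CCCCCCCC/C=C/C=C/CCCCCC(=O)N(C)OC | intermediate
8 | (9E,11E)-icosa-9,11-dien-1-yn-3-one | CCCCCCCC/C=C/C=C/CCCCCC(=O)C#C | intermediate
9 | methyl 4-oxobutanoate | COC(=O)CCC=O | starting material
10 | methyl (4R,13E,15E)-4-hydroxy-7-oxotetracosa-13,15-dien-5-ynoate | CCCCCCCC/C=C/C=C/CCCCCC(=O)C#C[C@H](O)CCC(=O)OC | intermediate (not isolated)
11 | (5R)-5-[(9E,11E)-3-oxoicosa-9,11-dien-1-yn-1-yl]dihydrofuran-2(3H)-one | CCCCCCCC/C=C/C=C/CCCCCC(=O)C#C[C@H]1CCC(=O)O1 | intermediate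
12 | (5R)-5-[(1E,9E,11E)-1-(diethylamino)-3-oxoicosa-1,9,11-trien-1-yl]dihydrofuran-2(3H)-one | CCCCCCCC/C=C/C=C/CCCCCC(=O)/C=C(/N(CC)CC)[C@H]1CCC(=O)O1 | intermediate (not isolated)
13 | (5R)-5-[(9E,11E)-3-oxoicosa-9,11-dienoyl]dihydrofuran-2(3H)-one | CCCCCCCC/C=C/C=C/CCCCCC(=O)CC(=O)[C@H]1CCC(=O)O1 | intermediate
14 | (6R)-3,6-dihydroxy-2-[(7E,9E)-octadeca-7,9-dienoyl]cyclohex-2-en-1-one (CNP0169831.1) | CCCCCCCC/C=C/C=C/CCCCCC(=O)C1=C(O)CC[C@@H](O)C1=O | target

**Totals**
Total step count: 7. Longest linear sequence: 6 steps (4 → 5 → 7 → 8 → 11 → 13 → 14).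

**Steps most likely to fail**

Step 5. The ynone donor is new for this catalyst. The α'-CH2 of 8 may be zincated instead and give aldol products, the acetylide may add to a second molecule of 8, and an unbranched aldehyde may give only moderate ee. The fallback keeps the C1–C6 disconnection but uses a simple silylalkyne as the acyl anion equivalent and builds the ynone afterwards. It sets out from 9 and 7 and comes back at 11. Aldehyde 9 and trimethylsilylacetylene under the same Me2Zn/ProPhenol conditions give methyl (R)-4-hydroxy-6-(trimethylsilyl)hex-5-ynoate F1. Catalytic TsOH closes it to (R)-5-[(trimethylsilyl)ethynyl]dihydrofuran-2(3H)-one F2, and TBAF/AcOH frees (R)-5-ethynyldihydrofuran-2(3H)-one F3. Amide 7 is reduced with i-Bu2AlH at −78 °C to (7E,9E)-octadeca-7,9-dienal F4. Ligand-free Me2Zn-mediated addition of F3 to F4 gives (5R)-5-[(9E,11E)-3-hydroxyicosa-9,11-dien-1-yn-1-yl]dihydrofuran-2(3H)-one F5 as both carbinol epimers, and MnO2 in CH2Cl2 oxidises it to 11.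

Step 6. The amine may deprotonate the propargylic C6–H (allene formation, loss of ee) before it adds, and acid hydrolysis of the enaminone may be slow or open the lactone. The fallback replaces amine addition and aqueous hydrolysis with an anhydrous hydroxide surrogate that fragments by itself. It sets out from 11 and comes back at 13. (E)-Benzaldoxime and Cs2CO3 in DMSO at rt add the oximate oxygen to the ynone β-carbon to give (5R)-5-[(1E,9E,11E)-1-{[(E)-benzylideneamino]oxy}-3-oxoicosa-1,9,11-trien-1-yl]dihydrofuran-2(3H)-one F6. This is not isolated: base removes the oxime C–H and expels the diketonate, and acidification gives 13.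

Step 7. The diketonate must reach the lactone carbonyl through a bridged (7-oxabicyclo[2.2.1]) tetrahedral intermediate. O-acylation, retro-Claisen cleavage or epimerisation at C6 could compete. The fallback closes the same C2–C3 bond on an open-chain methyl ester with the carbinol silylated. It sets out from 10 (taken after the work-up of step 5, before acid treatment) and comes back at 14. TBSOTf/2,6-lutidine gives methyl (4R,13E,15E)-4-[(tert-butyldimethylsilyl)oxy]-7-oxotetracosa-13,15-dien-5-ynoate F7. Et2NH adds to give methyl (4R,5E,13E,15E)-4-[(tert-butyldimethylsilyl)oxy]-5-(diethylamino)-7-oxotetracosa-5,13,15-trienoate F8, which aqueous AcOH/THF hydrolyses to methyl (4R,13E,15E)-4-[(tert-butyldimethylsilyl)oxy]-5,7-dioxotetracosa-13,15-dienoate F9. t-BuOK in THF effects an unstrained Dieckmann cyclisation to (6R)-6-[(tert-butyldimethylsilyl)oxy]-3-hydroxy-2-[(7E,9E)-octadeca-7,9-dienoyl]cyclohex-2-en-1-one F10, and HF·pyridine in THF removes the silyl group to give 14.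

**Further compounds**
F1 | step 5 | methyl (R)-4-hydroxy-6-(trimethylsilyl)hex-5-ynoate | C[Si](C)(C)C#C[C@H](O)CCC(=O)OC
F2 | step 5 | (R)-5-[(trimethylsilyl)ethynyl]dihydrofuran-2(3H)-one | C[Si](C)(C)C#C[C@H]1CCC(=O)O1
F3 | step 5 | (R)-5-ethynyldihydrofuran-2(3H)-one | C#C[C@H]1CCC(=O)O1
F4 | step 5 | (7E,9E)-octadeca-7,9-dienal | CCCCCCCC/C=C/C=C/CCCCCC=O
F5 | step 5 | (5R)-5-[(9E,11E)-3-hydroxyicosa-9,11-dien-1-yn-1-yl]dihydrofuran-2(3H)-one (both epimers at the new carbinol) | CCCCCCCC/C=C/C=C/CCCCCC(O)C#C[C@H]1CCC(=O)O1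
F6 | step 6 | (5R)-5-[(1E,9E,11E)-1-{[(E)-benzylideneamino]oxy}-3-oxoicosa-1,9,11-trien-1-yl]dihydrofuran-2(3H)-one | CCCCCCCC/C=C/C=C/CCCCCC(=O)/C=C(/O/N=C/c1ccccc1)[C@H]1CCC(=O)O1
F7 | step 7 | methyl (4R,13E,15E)-4-[(tert-butyldimethylsilyl)oxy]-7-oxotetracosa-13,15-dien-5-ynoate | CCCCCCCC/C=C/C=C/CCCCCC(=O)C#C[C@H](O[Si](C)(C)C(C)(C)C)CCC(=O)OC
F8 | step 7 | methyl (4R,5E,13E,15E)-4-[(tert-butyldimethylsilyl)oxy]-5-(diethylamino)-7-oxotetracosa-5,13,15-trienoate | CCCCCCCC/C=C/C=C/CCCCCC(=O)/C=C(/N(CC)CC)[C@H](O[Si](C)(C)C(C)(C)C)CCC(=O)OC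
F9 | step 7 | methyl (4R,13E,15E)-4-[(tert-butyldimethylsilyl)oxy]-5,7-dioxotetracosa-13,15-dienoate | CCCCCCCC/C=C/C=C/CCCCCC(=O)CC(=O)[C@H](O[Si](C)(C)C(C)(C)C)CCC(=O)OC
F10 | step 7 | (6R)-6-[(tert-butyldimethylsilyl)oxy]-3-hydroxy-2-[(7E,9E)-octadeca-7,9-dienoyl]cyclohex-2-en-1-one | CCCCCCCC/C=C/C=C/CCCCCC(=O)C1=C(O)CC[C@@H](O[Si](C)(C)C(C)(C)C)C1=O
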